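**Plan**
Numbering: pyranone O1, C2–C6; chain C7–C12; cyclohexane C13–C18. The retrosynthesis cuts C7=C8 (aldol–dehydration with a 6-ethylpyranone), C9=C10 and C11=C12 (two Wittig reactions), then the ring bond C13–C18, then C13–C14 (allyl/epoxide opening) and C16–C17 (alkenyl Grignard addition).
Enabling feature: in ring C13–C18 the oxygens O15–O18 share one face; on the chair with O15 and O17 both axial, C12 (on C13) and O18 are equatorial and trans, and C18 is attached to the fully substituted C17. A C12,C18-dialdehyde can therefore enolise only towards C13, and an enamine aldol with O15/O17 tied by silicon closes the ring.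
Forward: tiglic aldehyde and isopropenylmagnesium bromide give a dienol; Sharpless kinetic resolution sets C15/C16 (and C14 as an epoxide carbon); a hydroxyl-directed epoxidation sets C17; ylide homologation and allyl opening (inversion at C14) complete the chain with two terminal alkenes.
O16 acetate, O15/O17 silylene and a double ozonolysis give the dialdehyde; D-proline closes the only carbocycle (C13 and C18 from the locked chair and the matched catalyst). The side chain then grows outward, the pyranone (made separately in 3 steps) is joined last, and fluoride removes both silicon groups.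

Key step: step 9

Remark: the silicon lock is chosen as diisopropyl, because one substituent on silicon must lie endo over C13 in the bicyclo[3.3.1] array of the ring closure, where an isopropyl group can turn its C–H inward and a tert-butyl group cannot.

**Route**

Step 1
Reactants: 1 (E)-2-methylbut-2-enal (tiglic aldehyde); 2 isopropenylmagnesium bromide
Product: 3 rac-(E)-2,4-dimethylhexa-1,4-dien-3-ol
Conditions: THF, −78 → 0 °C; aq. work-up
Reagents that add atoms: none
Why: Grignard 1,2-addition of the alkenylmagnesium reagent to the enal carbonyl gives the doubly allylic carbinol, whose stereocentre (C16) is racemic here and is resolved in step 2.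

Step 2
Reactants: 3 rac-(E)-2,4-dimethylhexa-1,4-dien-3-ol
Product: 4 (S)-1-[(2S,3S)-2,3-dimethyloxiran-2-yl]-2-methylprop-2-en-1-ol
Conditions: Ti(OiPr)4 (0.2 equiv), L-(+)-diisopropyl tartrate (0.25 equiv), t-BuOOH (0.6 equiv), 4 Å MS, CH2Cl2, −20 °C
Reagents that add atoms: tert-butyl hydroperoxide, CC(C)(C)OO
Why: Sharpless kinetic resolution: with the L-(+)-tartrate complex only (S)-3 presents its electron-rich trisubstituted C14=C15 alkene in the matched arrangement, so oxygen is delivered to one face and the erythro epoxy alcohol (14S,15S,16S) should result, whereas (R)-3 is epoxidised much more slowly (and then mainly at its isopropenyl group) and is removed by chromatography.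

Step 3
Reactants: 4 (S)-1-[(2S,3S)-2,3-dimethyloxiran-2-yl]-2-methylprop-2-en-1-ol
Product: 5 (S)-[(2S,3S)-2,3-dimethyloxiran-2-yl][(2S)-2-methyloxiran-2-yl]methanol
Conditions: VO(acac)2 (3 mol %), t-BuOOH, CH2Cl2, 0 °C → rt
Reagents that add atoms: tert-butyl hydroperoxide, CC(C)(C)OO
Why: hydroxyl-directed vanadium-catalysed epoxidation of a 2-substituted secondary allylic alcohol: allylic 1,2-strain between the C17 methyl and the bulky oxiranyl group on C16 fixes the carbinol rotamer, so the peroxide bound at O16 reaches one face of C17=C18 and the erythro (16,17-anti) epoxide, 17S, is expected.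

Step 4
Reactants: 5 (S)-[(2S,3S)-2,3-dimethyloxiran-2-yl][(2S)-2-methyloxiran-2-yl]methanol
Product: 6 (1S,2S)-1-[(2S,3S)-2,3-dimethyloxiran-2-yl]-2-methylbut-3-ene-1,2-diol
Conditions: Me3S+ I− (5 equiv), n-BuLi (4.8 equiv), THF, −10 °C → rt
Reagents that add atoms: trimethylsulfonium iodide, C[S+](C)C.[I-]
Why: sulfonium-ylide homologation of an epoxide to an allylic alcohol: dimethylsulfonium methylide opens the terminal epoxide at the unhindered C18 methylene (the trisubstituted C14–C15 epoxide is inert and a Payne shift would need substitution at a tertiary carbon), and the sulfonium salt formed is deprotonated by excess ylide and loses dimethyl sulfide by α′,β-elimination to give the vinyl carbinol with C17 untouched.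

Step 5
Reactants: 6 (1S,2S)-1-[(2S,3S)-2,3-dimethyloxiran-2-yl]-2-methylbut-3-ene-1,2-diol; 7 allylmagnesium bromide
Product: 8 (3S,4S,5R,6S)-3,5,6-trimethylnona-1,8-diene-3,4,5-triol
Conditions: 7 (4 equiv), CuI (10 mol %), THF, −30 → 0 °C; aq. work-up
Reagents that add atoms: none
Why: CuI-catalysed Grignard opening of a 2,3-epoxy alcohol: the allyl group attacks the secondary C14 anti to the epoxide oxygen because C15 is fully substituted, so C14 is set by inversion (14S) and the epoxide oxygen becomes the tertiary O15 hydroxyl.

Step 6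
Reactants: 8 (3S,4S,5R,6S)-3,5,6-trimethylnona-1,8-diene-3,4,5-triol
Product: 9 (3S,4S,5R,6S)-3,5-dihydroxy-3,5,6-trimethylnona-1,8-dien-4-yl acetate
Conditions: Ac2O (1.2 equiv), DMAP (0.1 equiv), pyridine, CH2Cl2, 0 °C → rt
Reagents that add atoms: acetic anhydride, CC(=O)OC(C)=O
Why: DMAP-catalysed acetylation distinguishes the single secondary hydroxyl (O16) from the two tertiary ones, which do not acylate under these conditions.

Step 7
Reactants: 9 (3S,4S,5R,6S)-3,5-dihydroxy-3,5,6-trimethylnona-1,8-dien-4-yl acetate
Product: 10 (4S,5S,6R)-4-ethenyl-4,6-dimethyl-6-[(2S)-pent-4-en-2-yl]-2,2-di(propan-2-yl)-1,3,2-dioxasilinan-5-yl acetate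
Conditions: iPr2Si(OTf)2 (1.2 equiv), 2,6-lutidine (3 equiv), CH2Cl2, 0 → 40 °C
Reagents that add atoms: diisopropylsilyl bis(trifluoromethanesulfonate), CC(C)[Si](OS(=O)(=O)C(F)(F)F)(OS(=O)(=O)C(F)(F)F)C(C)C
Why: silylene formation: the bis-triflate is reactive enough to silylate tertiary alcohols, and after the first Si–O bond the second closes intramolecularly to the six-membered 1,3,2-dioxasilinane across the syn-related O15 and O17, the only free hydroxyls.

Step 8
Reactants: 10 (4S,5S,6R)-4-ethenyl-4,6-dimethyl-6-[(2S)-pent-4-en-2-yl]-2,2-di(propan-2-yl)-1,3,2-dioxasilinan-5-yl acetate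
Product: 12 (4R,5R,6R)-4-formyl-4,6-dimethyl-6-[(2S)-4-oxobutan-2-yl]-2,2-di(propan-2-yl)-1,3,2-dioxasilinan-5-yl acetate, via bis-ozonide 11 (not isolated)
Conditions: O3, CH2Cl2, −78 °C; PPh3 (2.5 equiv), −78 °C → rt; used directly
Reagents that add atoms: ozone, [O-][O+]=O
Why: ozonolysis with reductive work-up cleaves both terminal alkenes (the only C=C bonds) in one operation, giving the enolisable C12 aldehyde and the non-enolisable C18 aldehyde without touching the acetate or the silylene.

Step 9
Reactants: 12 (4R,5R,6R)-4-formyl-4,6-dimethyl-6-[(2S)-4-oxobutan-2-yl]-2,2-di(propan-2-yl)-1,3,2-dioxasilinan-5-yl acetate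
Product: 13 (13R,14S,15R,16R,17S,18S)-16-acetoxy-18-hydroxy-14,15,17-trimethyl-15,17-O-(diisopropylsilanediyl)cyclohexane-13-carbaldehyde (target numbering)
Conditions: D-proline (20 mol %), CH2Cl2, rt; aq. work-up, short silica plug
Reagents that add atoms: none
Why: Only the C12 aldehyde can form an enamine with D-proline, because C18 is attached to the fully substituted C17; the nucleophilic carbon of that enamine (C13) attacks the C18 carbonyl while the catalyst's carboxylic acid hydrogen-bonds to its oxygen, and hydrolysis of the iminium releases the catalyst (enamine aldol; the closest known reaction type is the proline-catalysed enolexo aldolisation of heptane-1,7-dials to trans-2-hydroxycyclohexanecarbaldehydes). The cyclohexane C13–C18 closes in the 6-enolexo-exo-trig mode through a chair-like transition state. The silylene ties O15 to O17, so on this chair both must be axial, the ring cannot flip, and the C14 methyl is axial, where it also avoids allylic strain with the exocyclic enamine. C13 is set because the enamine carbon then carries C12 equatorial, and C18 is set because the carbonyl oxygen, held by the acid, points equatorial and anti to C12 across the new bond, giving the trans-diequatorial 13R,18S pair. The step needs site selectivity between the two aldehydes, secured by the missing α-hydrogen next to C18, and diastereoselectivity at C13/C18, secured by the locked chair and reinforced by D-proline, the enantiomer whose acid-directed transition state leads to this pair.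

Step 10
Reactants: 13 hydroxy aldehyde (key-step product)
Product: 14 18-O-triethylsilyl ether of 13
Conditions: Et3SiOTf (1.2 equiv), 2,6-lutidine (2 equiv), CH2Cl2, −78 °C
Reagents that add atoms: triethylsilyl trifluoromethanesulfonate, CC[Si](CC)(CC)OS(=O)(=O)C(F)(F)F
Why: silylation with a silyl triflate and a hindered pyridine base at low temperature caps the equatorial C18 hydroxyl faster than the aldehyde can enolise, which blocks retro-aldol and β-elimination pathways and keeps O18 out of the later mesylation.

Step 11
Reactants: 14 18-O-triethylsilyl ether of 13; 15 2-(triphenylphosphoranylidene)propanal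
Product: 16 (E)-enal: 14 with –CH=C(CH3)–CHO on C13 in place of the formyl group
Conditions: 15 (1.5 equiv), toluene, 80 °C
Reagents that add atoms: none
Why: Wittig olefination with the formyl-stabilised ylide gives the trisubstituted enal directly at the aldehyde oxidation level (no hydride step that would endanger the acetate) and with the E geometry at C11=C12 typical of stabilised ylides.

Step 12
Reactants: 16 (E)-enal; 17 (triphenylphosphoranylidene)acetaldehyde
Product: 18 (2E,4E)-dienal: 14 with –CH=C(CH3)–CH=CH–CHO on C13
Conditions: 17 (1.2 equiv), toluene, 80 °C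
Reagents that add atoms: none
Why: a second Wittig reaction with the formylmethylene ylide extends the enal by two carbons and sets C9=C10 as E, the ylide being kept near one equivalent so that the less hindered product is not homologated again.

Step 13
Reactants: 19 methyl 2-methyl-3-oxopentanoate; 20 N-methoxy-N-methylpropanamide
Product: 22 methyl 2,4-dimethyl-3,5-dioxoheptanoate, via dilithium dianion 21 (not isolated)
Conditions: LiN(iPr)2 (2.3 equiv), THF, −78 → 0 °C; 20, −78 → 0 °C; aq. HCl
Reagents that add atoms: none
Why: Claisen-type acylation: the dianion of the β-keto ester reacts at its more nucleophilic γ-carbon with the Weinreb amide, whose chelated tetrahedral adduct survives until work-up and prevents over-addition.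

Step 14
Reactants: 22 methyl 2,4-dimethyl-3,5-dioxoheptanoate
Product: 23 6-ethyl-4-hydroxy-3,5-dimethyl-2H-pyran-2-one
Conditions: DBU (1.5 equiv), toluene, 60 °C; aq. HCl
Reagents that add atoms: none
Why: base-mediated enol-lactonisation: the enolate oxygen of the terminal ketone attacks the methyl ester (6-exo-trig) and methanol is lost to give the 4-hydroxy-2-pyranone.

Step 15
Reactants: 23 6-ethyl-4-hydroxy-3,5-dimethyl-2H-pyran-2-one
Product: 25 6-ethyl-2-methoxy-3,5-dimethyl-4H-pyran-4-one, via pyrylium triflate 24 (not isolated)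
Conditions: MeOTf (1.5 equiv), CH2Cl2, rt; aq. NaHCO3
Reagents that add atoms: methyl trifluoromethanesulfonate, COS(=O)(=O)C(F)(F)F
Why: O-methylation with a hard methylating agent occurs at the lactone carbonyl oxygen, the most nucleophilic site of the neutral 2-pyranone, to give a 4-hydroxy-2-methoxypyrylium salt that loses its hydroxyl proton on basic work-up, so the 2-methoxy-4-pyranone and not the 4-methoxy-2-pyranone is formed.

Step 16
Reactants: 18 (2E,4E)-dienal; 25 6-ethyl-2-methoxy-3,5-dimethyl-4H-pyran-4-one
Product: 27 C8 aldol adduct (mixture of C7/C8 diastereomers), via lithiated pyranone 26 (not isolated)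
Conditions: 25 (1.3 equiv), LiN(SiMe3)2 (1.25 equiv), THF, −78 °C; 18, −78 °C; AcOH, −78 °C
Reagents that add atoms: none
Why: vinylogous aldol addition: the amide base removes a proton from the 6-ethyl methylene (the only position conjugated with the pyranone carbonyl) and the resulting dienolate adds 1,2 to the dienal at −78 °C faster than it can attack the acetate, the two new stereocentres (C7, C8) being removed again in step 17.

Step 17
Reactants: 27 C8 aldol adduct
Product: 29 15,17-O-diisopropylsilylene-18-O-triethylsilyl amaurone A, via C8 mesylate 28 (not isolated)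
Conditions: MsCl (1.5 equiv), Et3N (3 equiv), CH2Cl2, 0 °C; DBU (3 equiv), rt
Reagents that add atoms: none
Why: mesylation of the C8 carbinol followed by DBU-promoted E1cB elimination through the pyranone-stabilised C7 carbanion gives the fully conjugated tetraene with the thermodynamically preferred 7E geometry (pyranone anti to C9).

Step 18
Reactants: 29 15,17-O-diisopropylsilylene-18-O-triethylsilyl amaurone A
Product: 30 amaurone A
Conditions: HF·pyridine, pyridine, THF, 0 °C → rt
Reagents that add atoms: none
Why: fluoride-driven Si–O cleavage (desilylation) removes the triethylsilyl ether and the silylene in one operation, while the buffered, weakly acidic medium leaves the acetate on O16 and the pyranone and tetraene intact.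

**Compound list**

1 | (E)-2-methylbut-2-enal (tiglic aldehyde) | C/C=C(\C)C=O | starting material
2 | isopropenylmagnesium bromide | C=C(C)[Mg]Br | starting material
3 | rac-(E)-2,4-dimethylhexa-1,4-dien-3-ol | C/C=C(\C)C(O)C(C)=C | intermediate
4 | (S)-1-[(2S,3S)-2,3-dimethyloxiran-2-yl]-2-methylprop-2-en-1-ol | C[C@@H]1O[C@@]1(C)[C@@H](O)C(C)=C | intermediate
5 | (S)-[(2S,3S)-2,3-dimethyloxiran-2-yl][(2S)-2-methyloxiran-2-yl]methanol | C[C@@H]1O[C@@]1(C)[C@@H](O)[C@]2(C)CO2 | intermediate
6 | (1S,2S)-1-[(2S,3S)-2,3-dimethyloxiran-2-yl]-2-methylbut-3-ene-1,2-diol | C[C@@H]1O[C@@]1(C)[C@@H](O)[C@@](C)(O)C=C | intermediate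
7 | allylmagnesium bromide | C=CC[Mg]Br | starting material
8 | (3S,4S,5R,6S)-3,5,6-trimethylnona-1,8-diene-3,4,5-triol | C=CC[C@H](C)[C@@](C)(O)[C@@H](O)[C@@](C)(O)C=C | intermediate
9 | (3S,4S,5R,6S)-3,5-dihydroxy-3,5,6-trimethylnona-1,8-dien-4-yl acetate | C=CC[C@H](C)[C@@](C)(O)[C@@H](OC(C)=O)[C@@](C)(O)C=C | intermediate
10 | (4S,5S,6R)-4-ethenyl-4,6-dimethyl-6-[(2S)-pent-4-en-2-yl]-2,2-di(propan-2-yl)-1,3,2-dioxasilinan-5-yl acetate | C=CC[C@H](C)[C@@](C)(O[Si]2(C(C)C)C(C)C)[C@@H](OC(C)=O)[C@@](C)(O2)C=C | intermediate
11 | bis-ozonide of 10 (a 1,2,4-trioxolane at each former alkene; mixture at the ozonide carbons) | O1OCOC1C[C@H](C)[C@@](C)(O[Si]2(C(C)C)C(C)C)[C@@H](OC(C)=O)[C@@](C)(O2)C3OCOO3 | intermediate (not isolated)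
12 | (4R,5R,6R)-4-formyl-4,6-dimethyl-6-[(2S)-4-oxobutan-2-yl]-2,2-di(propan-2-yl)-1,3,2-dioxasilinan-5-yl acetate (C12,C18-dialdehyde, key-step precursor) | O=CC[C@H](C)[C@@](C)(O[Si]2(C(C)C)C(C)C)[C@@H](OC(C)=O)[C@@](C)(O2)C=O | intermediate
13 | (13R,14S,15R,16R,17S,18S)-16-acetoxy-18-hydroxy-14,15,17-trimethyl-15,17-O-(diisopropylsilanediyl)cyclohexane-13-carbaldehyde (key-step product; O15–O18 on one ring face, C14 methyl and C13 formyl on the other) | O=C[C@@H]1[C@H](C)[C@@](C)(O[Si]2(C(C)C)C(C)C)[C@@H](OC(C)=O)[C@@](C)(O2)[C@H]1O | intermediate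
14 | 18-O-triethylsilyl ether of 13 (ring configuration unchanged) | O=C[C@@H]1[C@H](C)[C@@](C)(O[Si]2(C(C)C)C(C)C)[C@@H](OC(C)=O)[C@@](C)(O2)[C@H]1O[Si](CC)(CC)CC | intermediate
15 | 2-(triphenylphosphoranylidene)propanal | CC(C=O)=P(c1ccccc1)(c1ccccc1)c1ccccc1 | starting material
16 | (E)-2-methyl-3-[ring]prop-2-enal, ring = C13 of 14 (ring configuration unchanged) | O=C/C(C)=C/[C@@H]1[C@H](C)[C@@](C)(O[Si]2(C(C)C)C(C)C)[C@@H](OC(C)=O)[C@@](C)(O2)[C@H]1O[Si](CC)(CC)CC | intermediate
17 | (triphenylphosphoranylidene)acetaldehyde | O=CC=P(c1ccccc1)(c1ccccc1)c1ccccc1 | starting material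
18 | (2E,4E)-4-methyl-5-[ring]penta-2,4-dienal, ring = C13 of 14 (ring configuration unchanged) | O=C/C=C/C(C)=C/[C@@H]1[C@H](C)[C@@](C)(O[Si]2(C(C)C)C(C)C)[C@@H](OC(C)=O)[C@@](C)(O2)[C@H]1O[Si](CC)(CC)CC | intermediate
19 | methyl 2-methyl-3-oxopentanoate | CCC(=O)C(C)C(=O)OC | starting material
20 | N-methoxy-N-methylpropanamide | CCC(=O)N(C)OC | starting material
21 | dilithium dianion (bis-enolate) of 19 | [Li+].[Li+].CC=C([O-])C(C)=C([O-])OC | intermediate (not isolated)
22 | methyl 2,4-dimethyl-3,5-dioxoheptanoate (stereoisomer/tautomer mixture) | CCC(=O)C(C)C(=O)C(C)C(=O)OC | intermediate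
23 | 6-ethyl-4-hydroxy-3,5-dimethyl-2H-pyran-2-one | CCc1oc(=O)c(C)c(O)c1C | intermediate
24 | 6-ethyl-4-hydroxy-2-methoxy-3,5-dimethylpyrylium trifluoromethanesulfonate | CCc1[o+]c(OC)c(C)c(O)c1C.[O-]S(=O)(=O)C(F)(F)F | intermediate (not isolated)
25 | 6-ethyl-2-methoxy-3,5-dimethyl-4H-pyran-4-one | CCc1oc(OC)c(C)c(=O)c1C | intermediate
26 | lithium salt of 25 deprotonated at the 6-ethyl methylene | [Li+].C[CH-]c1oc(OC)c(C)c(=O)c1C | intermediate (not isolated)
27 | aldol adduct: 6-[(4E,6E)-3-hydroxy-6-methyl-7-(ring)hepta-4,6-dien-2-yl]pyranone, ring = C13 of 14, mixture at C7/C8 | COc1oc(C(C)C(O)/C=C/C(C)=C/[C@@H]2[C@H](C)[C@@](C)(O[Si]3(C(C)C)C(C)C)[C@@H](OC(C)=O)[C@@](C)(O3)[C@H]2O[Si](CC)(CC)CC)c(C)c(=O)c1C | intermediate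
28 | C8 methanesulfonate of 27 | COc1oc(C(C)C(OS(C)(=O)=O)/C=C/C(C)=C/[C@@H]2[C@H](C)[C@@](C)(O[Si]3(C(C)C)C(C)C)[C@@H](OC(C)=O)[C@@](C)(O3)[C@H]2O[Si](CC)(CC)CC)c(C)c(=O)c1C | intermediate (not isolated)
29 | 15,17-O-diisopropylsilylene-18-O-triethylsilyl amaurone A (7E,9E,11E) | COc1oc(/C(C)=C/C=C/C(C)=C/[C@@H]2[C@H](C)[C@@](C)(O[Si]3(C(C)C)C(C)C)[C@@H](OC(C)=O)[C@@](C)(O3)[C@H]2O[Si](CC)(CC)CC)c(C)c(=O)c1C | intermediate
30 | amaurone A (13R,14S,15R,16R,17S,18S; 7E,9E,11E) | COc1oc(/C(C)=C/C=C/C(C)=C/[C@@H]2[C@H](C)[C@@](C)(O)[C@@H](OC(C)=O)[C@@](C)(O)[C@H]2O)c(C)c(=O)c1C | target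

**Step count and risks**

Total: 18 steps. Longest linear sequence: 15 steps (steps 1–12 and 16–18, from tiglic aldehyde); the pyranone branch (steps 13–15) is 3 steps.

Steps most likely to fail:

Step 9 (ring closure). The enamine has to attack a neopentyl aldehyde inside a strained bicyclo[3.3.1] array, so turnover may be slow, and the amine may instead promote β-elimination of the new C18 hydroxyl or epimerisation at C13. Fallback: from 12, Et3SiOTf and Et3N in CH2Cl2 at 0 °C would convert the only enolisable aldehyde into the C12 triethylsilyl enol ether F1. BF3·OEt2 in CH2Cl2 at −78 °C would then form the same C13–C18 bond by an intramolecular Mukaiyama aldol reaction through the same tethered chair, with the bulky boron-bound oxygen equatorial, and the route is rejoined at 13.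

Step 11 (first Wittig). The formyl-stabilised ylide is weakly nucleophilic and the aldehyde is α-branched and hindered, so the heating needed may cause β-elimination of the silyloxy group or loss of configuration at C13 before olefination is complete. Fallback: from 14, S-ethyl 2-(triphenylphosphoranylidene)propanethioate in CH2Cl2 at room temperature would give the (E)-thioester F2. A Fukuyama reduction (Et3SiH, Pd/C, acetone, rt) would then bring it to the aldehyde level without a hydride reagent that attacks the acetate, rejoining the route at 16.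

Step 2 (kinetic resolution). The rate difference between matched epoxidation of the trisubstituted alkene in (S)-3 and epoxidation of the isopropenyl group in (R)-3 may be too small, or the doubly allylic carbinol may ionise on the Lewis-acidic titanium, giving a low-yielding mixture that is hard to separate. Fallback: set C14/C15 on a primary allylic alcohol instead. From 1, NaBH4/CeCl3·7H2O in MeOH would give (E)-2-methylbut-2-en-1-ol F3. Sharpless asymmetric epoxidation (Ti(OiPr)4, L-(+)-diisopropyl tartrate, t-BuOOH, −20 °C) would give [(2S,3S)-2,3-dimethyloxiran-2-yl]methanol F4, and Parikh–Doering oxidation (SO3·pyridine, DMSO, Et3N) would give (2R,3S)-2,3-dimethyloxirane-2-carbaldehyde F5. Addition of 2 in THF at −78 °C, with the nucleophile approaching anti to the epoxide C–O bond, is expected to favour the erythro adduct, which is 4; the C16 epimer would be removed by chromatography.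

**Further compounds**

F1 | step 9 | C12 triethylsilyl enol ether of dialdehyde 12 (E/Z mixture) | CC[Si](CC)(CC)OC=C[C@H](C)[C@@](C)(O[Si]1(C(C)C)C(C)C)[C@@H](OC(C)=O)[C@@](C)(O1)C=O
F2 | step 11 | S-ethyl (E)-2-methyl-3-[ring]prop-2-enethioate, ring = C13 of 14 | CCSC(=O)/C(C)=C/[C@@H]1[C@H](C)[C@@](C)(O[Si]2(C(C)C)C(C)C)[C@@H](OC(C)=O)[C@@](C)(O2)[C@H]1O[Si](CC)(CC)CC
F3 | step 2 | (E)-2-methylbut-2-en-1-ol | C/C=C(\C)CO
F4 | step 2 | [(2S,3S)-2,3-dimethyloxiran-2-yl]methanol | C[C@@H]1O[C@@]1(C)CO
F5 | step 2 | (2R,3S)-2,3-dimethyloxirane-2-carbaldehyde | C[C@@H]1O[C@@]1(C)C=O
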